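The numbers in the tables stem from a simulated flask for substances that don't exist.

Reagent still in the feed cannot react, so a fed flask cannot work on its whole charge for the whole run.

common to all: left-handed substrate 0.050 M; right-handed substrate 0.050 M

|  | reagent | catalyst | temperature | remark | time |
|---|---|---|---|---|---|
| dusk | 0.060 M (fed, over 30 min) | 2.5 mM | 35 °C | run made earlier; the fed solution adds 0.10 times the starting volume |  |
| noon | 0.060 M (fed, over 30 min) | 5.1 mM | 50 °C | run made earlier; the fed solution adds 0.10 times the starting volume |  |
| autumn | 0.060 M (fed, over 30 min) | 12 mM | 35 °C | run made earlier; the fed solution adds 0.10 times the starting volume |  |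
| west | 0.0600 M (fed, over 30 min) | 10 mM | 50 °C | the fed solution adds 0.10 times the starting volume | 50 min |
| south-east | 0.0600 M | 3.0 mM | 50 °C | everything together at the start, the whole solution of reagent included, so that from the start the volume is larger by 0.10 times the starting volume | 50 min |

| run | time / min | left-handed product / % |
|---|---|---|
| dusk | 10.0 | 0.6 |
| dusk | 20.0 | 1.8 |
| dusk | 30.0 | 2.7 |
| dusk | 40.0 | 4.1 |
| dusk | 50.0 | 5.5 |
| noon | 2.00 | 0.1 |
| noon | 6.00 | 0.5 |
| noon | 12.0 | 1.3 |
| noon | 20.0 | 4.6 |
| noon | 25.0 | 6.6 |
| autumn | 4.00 | 0.6 |
| autumn | 12.0 | 1.7 |
| autumn | 25.0 | 6.9 |
| autumn | 40.0 | 13.5 |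
| autumn | 50.0 | 15.9 |

(readings scatter by 0.5 percentage points)

- catalyst is single-handed; left-handed substrate and right-handed substrate are mirror images of each other, charged as a racemate, each of them at the stated concentration
- charges are per starting volume, the dose included; the dosed solution carries all of it

- the flask that ends with the higher amount of left-handed product, in percent of the left-handed substrate and right-handed substrate together charged, or "neither" when 2 percentage points or less lies between them (west / south-east / neither)
- final left-handed product, as a percentage of the left-handed substrate and right-handed substrate together charged, in west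
- final left-handed product, as a percentage of the left-handed substrate and right-handed substrate together charged, in south-east

Counted as minutes of whole charge, a steady feed costs half the feed time: west gets 35.0 min, south-east, with everything in from the start, gets 50 min, and noon at its last reading has had 10.4 min. Call the reach the fraction of both substrates charged that would stand as left-handed product if nothing were used up, and take it as proportional to catalyst times those minutes, the reagent charge being equal. Scaling noon's 6.6% this way gives west 43.5%.

The dusk and autumn runs object. At 35 °C, 4.80 times the catalyst lifts 5.5% to 15.9%, not to 26.4%. So let the inverse of the product be the inverse of the reach plus a drag, which stands for what is used up, among it reagent, the limiting reagent at 0.0600 M against 0.100 M of both substrates. That pair gives a drag of 2.50. But dusk carries drag too, and putting this value back raises dusk's reach to 6.38% and the drag to 3.02, the drag of the reach.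

Noon's reach is then 8.24%. West reaches 54.3% and ends near 20.6%; south-east reaches 23.3% and ends near 13.7%.

One doubt remains: the drag was read at 35 °C and these flasks run at 50 °C. The first drag instead gives 23.0% and 14.7%, and the gap stays above the margin. At 25.0 min the same rule gives west 10.9% and south-east 8.61%, so the two flasks part late.

The forecast names west, with 19% and 12.5%, and reads the same slowing differently: “Catalyst order looks sub-linear, about 0.7”. The reckoning here keeps catalyst proportional and lands higher.

West ends at 21.3% and south-east at 14.0%.

    reagent + catalyst + left-handed substrate → catalyst + left-handed product (k = 1.20 L² mol⁻² s⁻¹, Ea = 51.0 kJ mol⁻¹)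
    reagent + catalyst + right-handed substrate → catalyst + right-handed product (k = 0.740 L² mol⁻² s⁻¹, Ea = 38.0 kJ mol⁻¹)
    left-handed product ⇌ right-handed product (k = 7.80 × 10⁻⁴ s⁻¹, Ea = 92.0 kJ mol⁻¹)
    (constants at 50 °C)

Beside its left-handed product, west holds 20.2% of right-handed product. A neighbour of south-east with 0.012 M catalyst, its reagent charge unchanged, has a reach of 93.1%, and the drag of 3.02 brings it to 24.4%. That neighbour gives 25.4%.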